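## The problem

The target is built from three guaiacyl-type arenes. A 4-hydroxy-3-methoxyphenyl ring (ring A) sits on C2 of a 7-methoxy-2,3-dihydrobenzofuran (dihydrofuran ring B fused to benzene ring C), and C5 of ring C is bonded to C2' of a 7'-methoxybenzofuran (furan ring D fused to benzene ring E) that carries a 3-hydroxypropyl chain at C5'. The only stereocentres are C2 (S) and C3 (R) of ring B, adjacent and trans. Nothing else in the molecule is stereogenic, so their absolute sense must come from a reagent or catalyst, while their relative sense is helped by the preference of the 2-aryl and 3-CH2X groups for the trans ring; once one centre is fixed the other can be steered. The structure is fragile in defined ways: the para-hydroxyl of ring A makes the benzylic C2–O1 bond ionisable (quinone methide formation), a carbonyl group on the C3 carbon invites β-elimination of the ring C phenoxide, and the benzylic ether and the C2'=C3' bond rule out hydrogenolytic deprotection. The C5–C2' link joins two electron-rich rings and has to be made beside a phenol and two primary alcohols. The feature that gives the shortest access to ring B is that C2 is bonded within the ring only to O1 and C3, so it can be delivered as one carbon that is first nucleophilic (towards C3) and then electrophilic (towards O1). The hydroxymethyl group on C3 can be read as the remnant of a nitro group that made C3 an acceptor, and the remaining ring atoms O1–C7a–C3a–C3, the C7 methoxyl and a C5 handle para to O1 are all present in an ortho-hydroxy-β-nitrostyrene.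

## Retrosynthesis

**Ring D: O1'–C2' and C3'–C3a'.** The target 24 is cut into the terminal alkyne 20 and the iodophenol 22; the two alkyne carbons become C2' and C3'. The neighbouring cut, the C5–C2' bond, would need a preformed benzofuran made by acid cyclisation and a round of protecting groups. Cutting inside ring D lets one palladium/copper operation join the halves and close the ring under amine base with every hydroxyl free. Both 20 and 22 are much simpler than 24, and 22 is one iodination away from dihydroconiferyl alcohol 21. The forward reaction must couple faster than the alkyne dimerises and must carry the alkynylphenol 23 on to the furan.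

**C5–C(sp).** Alkyne 20 is traced through the silylalkyne 19 to the aryl bromide 17 and ethynyltrimethylsilane 18. The bromine is para to O1 and arrives with the salicylaldehyde, so no late halogenation with its regiochemical question is needed. Methanolysis of 19 removes the silyl group and the pivalate together. The forward coupling asks for oxidative addition into an electron-rich aryl bromide beside a free alcohol and an aryl ester.

**C3 side chain.** The hydroxymethyl group of 17 is taken back to the carboxylic acid 16 and this to the nitromethyl group of 14. The Nef route through the C3 aldehyde was set aside because that aldehyde can open ring B by β-elimination. Nitrite-mediated oxidation reaches the acid under weakly acidic conditions, and borane then reduces the acid beside pivalate and bromide. The skeleton is not simplified, but the nitro group that polarises the next cut is uncovered.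

**Ring B: C2–C3 and O1–C2 (key cut).** Compound 14 falls into the nitrovinylphenol 3 (the four-atom unit O1–C7a–C3a–C3) and the benzylsulfonium salt 11 (the one-carbon unit C2). Cutting O1–C2 alone would leave an open chain whose two stereocentres need their own asymmetric synthesis. Cutting C3–C3a (carbene C–H insertion) gives the cis ring first and needs a diazo ester several steps from catalogue material. The double cut removes the ring and both stereocentres at once and leaves two monocyclic aromatics without carbon stereocentres, the chirality resting in a recoverable C2-symmetric sulfide. The forward step must add the ylide 12 to the nitroalkene carbon and not be intercepted by the phenoxide oxygen, must close the betaine 13 through oxygen, and must distinguish the ylide faces.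

**Nitroalkene.** Compound 3 is cut at its C=C bond into 5-bromo-o-vanillin 1 and nitromethane 2 (Henry condensation). The phenol stays free because it is the nucleophile of the key step, so 3 is one step from catalogue.

**Sulfonium salt.** Salt 11 is cut at S–CH2 into the benzylic bromide 10 and the sulfide 6. Bromide 10 goes back through alcohol 9 and aldehyde 8 to vanillin 7. The pivalate is chosen because it tempers the para oxygen, which keeps 10 and 11 from ionising, and because it withstands carbonate in acetonitrile. Sulfide 6 goes back through the dimesylate 5 to (2R,5R)-hexane-2,5-diol 4, each displacement inverting. Triflate is chosen as counter-ion so that bromide cannot reverse the alkylation.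

**Iodophenol.** Compound 22 is cut at C–I to dihydroconiferyl alcohol 21; only one position ortho or para to the phenol is open.

## Roads not taken

**Alternative 1:** Here ring C itself is cut, at C3a–C7a and C6–C7, so that it unravels to a 2,4-disubstituted furan and an alkyne. In the forward sense the cationic gold complex (Ph3P)AuNTf2 would isomerise the ethynyl ether A2, in which both stereocentres already stand on an open chain, to the 7-hydroxy dihydrobenzofuran A1. The furan attacks the gold-activated triple bond, the bicyclic intermediate opens, and the former furan oxygen becomes the phenol at C7 while rings B and C form together.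
- Merits: the isomerisation is fully atom-economic, the mechanism fixes the position of the C7 oxygen, and C2 and C3 are untouched in the step, so they could be set beforehand by a dependable acyclic method such as an auxiliary-controlled aldol reaction.
- Weak points: A2 joins a terminal ynol ether to a secondary benzylic oxygen next to an electron-rich ring. It is hard to make and prone to hydration, and the Lewis-acidic gold can ionise this very C–O bond, which is the C2 stereocentre. The furan must carry the whole benzofuran unit at its C4, an awkward pattern. A1 still needs methylation at O7 and three desilylations.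
- Comparison: in stereochemical security this road is better than the chosen one, since it relies on established acyclic control and not on a new annulation. The chosen plan sets brevity against it: ring C with its methoxyl and bromine is bought in 1, and ring B is made from 3 and 11 in one step, whereas A2 alone would take a sequence comparable in length to the whole chosen route.

**Alternative 2:** The cut is O1–C2 alone. The acid A4 has C3 in place and a carboxyl group on the future C2. At a graphite anode under constant current in an alcohol solvent it would be decarboxylated (non-Kolbe oxidation); the benzylic cation, a protonated quinone methide of ring A, would be captured by the ortho phenol of ring C to give the bromo diol A3.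
- Merits: the stereochemical problem shrinks to one centre, since C2 is created under the influence of C3 and the trans ring is favoured. No reagent is consumed besides current. A3 carries the free phenol, so the pivalate of the chosen route and its removal would be unnecessary, and A3 could enter the same alkyne endgame. In these respects it is the better plan.
- Weak points: two free electron-rich phenols are oxidised at lower potential than a carboxylate, the solvent competes with the phenol for the cation, and the γ-hydroxy acid A4 tends to close to its lactone. The enantioselective construction of C3 in A4 needs a sequence of its own, in which a carbon is built in only to be expelled.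
- Comparison: the chosen plan sets against this that C2–C3, O1–C2 and both centres come from two aromatic pieces, each a few steps from catalogue, with the chiral information in a sulfide that the key step returns.

**Alternative 3:** This cut concerns ring D only, at C3'–C3a'. The acetal A6, an α-aryloxy aldehyde dimethyl acetal with ring E attached through O1', would be heated with Amberlyst 15 in chlorobenzene. The oxocarbenium ion attacks the only free ortho carbon of ring E, and loss of two molecules of alcohol gives the benzofuran as its tris-pivalate A5.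
- Merits: cheap and metal-free, regiochemistry decided by the substitution pattern, and a single deprotection from the target. In regiocontrol it equals the chosen ring D construction.
- Weak points: hot sulfonic acid meets the benzylic C2–O1 bond of ring B (epimerisation through ring opening). It also meets the aryloxy-bearing benzylic carbon of A6, where loss of the phenol or aryl migration can precede cyclisation. A6 must be assembled by linear steps at C5 of a late, precious intermediate. The plan is silent on C2 and C3, for which something like the key step of the chosen route would still be needed.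
- Comparison: the chosen plan sets against it a ring D closure under amine base at 60 °C that joins the halves 20 and 22 in the same operation.

Key step: step 8

Assumption: the benzylidene ylide of 2,5-dimethylthiolane is taken to turn towards the nitroalkene the face it turns towards aldehydes in epoxidation, which points to the (2S,5S)-sulfide for a (2S) centre; if the sense proved opposite, the antipodal sulfide from (2S,5S)-hexane-2,5-diol would be used with no other change.

## Route

Step 1
Reactants: 1 5-bromo-2-hydroxy-3-methoxybenzaldehyde (5-bromo-o-vanillin); 2 nitromethane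
Product: 3 4-bromo-2-methoxy-6-[(E)-2-nitroethenyl]phenol
Conditions: NH4OAc, AcOH, 100 °C
Reagents that add atoms: none
Why: Henry condensation of a salicylaldehyde with nitromethane under ammonium acetate catalysis; loss of water gives the conjugated (E)-nitroalkene and the free phenol is tolerated.

Step 2
Reactants: 4 (2R,5R)-hexane-2,5-diol
Product: 5 (2R,5R)-hexane-2,5-diyl dimethanesulfonate
Conditions: MsCl, Et3N, CH2Cl2, 0 °C
Reagents that add atoms: methanesulfonyl chloride, CS(=O)(=O)Cl
Why: O-sulfonylation of secondary alcohols; no bond to a stereocentre is broken, so both centres stay (R).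

Step 3
Reactants: 5 (2R,5R)-hexane-2,5-diyl dimethanesulfonate
Product: 6 (2S,5S)-2,5-dimethylthiolane
Conditions: Na2S·9H2O, DMSO, rt; distillation
Reagents that add atoms: sodium sulfide, [Na+].[Na+].[S-2]
Why: Double SN2 displacement by sulfide, the second being a 5-exo-tet ring closure; each displacement inverts, which turns the (R,R)-dimesylate into the (S,S)-thiolane.

Step 4
Reactants: 7 vanillin (4-hydroxy-3-methoxybenzaldehyde)
Product: 8 4-formyl-2-methoxyphenyl 2,2-dimethylpropanoate
Conditions: PivCl, Et3N, DMAP (cat.), CH2Cl2, 0 °C to rt
Reagents that add atoms: pivaloyl chloride, CC(C)(C)C(=O)Cl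
Why: O-acylation of a phenol; the pivalate lowers the donor power of the para oxygen and resists carbonate in an aprotic solvent.

Step 5
Reactants: 8 4-formyl-2-methoxyphenyl 2,2-dimethylpropanoate
Product: 9 4-(hydroxymethyl)-2-methoxyphenyl 2,2-dimethylpropanoate
Conditions: NaBH4, THF/MeOH, 0 °C
Reagents that add atoms: none
Why: Borohydride reduction of an aromatic aldehyde; the hindered aryl pivalate is not attacked at 0 °C.

Step 6
Reactants: 9 4-(hydroxymethyl)-2-methoxyphenyl 2,2-dimethylpropanoate
Product: 10 4-(bromomethyl)-2-methoxyphenyl 2,2-dimethylpropanoate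
Conditions: PBr3, CH2Cl2, 0 °C
Reagents that add atoms: phosphorus tribromide, BrP(Br)Br
Why: Standard conversion of a benzylic alcohol into the bromide; the aryl ester survives the nearly neutral conditions.

Step 7
Reactants: 10 4-(bromomethyl)-2-methoxyphenyl 2,2-dimethylpropanoate; 6 (2S,5S)-2,5-dimethylthiolane
Product: 11 (2S,5S)-1-(3-methoxy-4-pivaloyloxybenzyl)-2,5-dimethylthiolanium trifluoromethanesulfonate
Conditions: LiOTf, CH2Cl2/H2O, rt
Reagents that add atoms: lithium trifluoromethanesulfonate, [Li+].[O-]S(=O)(=O)C(F)(F)F
Why: S-alkylation of a dialkyl sulfide by a benzylic bromide, driven by passage of bromide into the water layer and pairing of the sulfonium ion with triflate; the two lone pairs of the C2-symmetric sulfide are equivalent, so a single salt forms.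

Step 8
Reactants: 3 4-bromo-2-methoxy-6-[(E)-2-nitroethenyl]phenol; 11 (2S,5S)-1-(3-methoxy-4-pivaloyloxybenzyl)-2,5-dimethylthiolanium trifluoromethanesulfonate
Product: 14 4-[(2S,3R)-5-bromo-7-methoxy-3-(nitromethyl)-2,3-dihydro-1-benzofuran-2-yl]-2-methoxyphenyl 2,2-dimethylpropanoate, via sulfonium ylide 12 (not isolated), via nitronate betaine 13 (not isolated)
Conditions: K2CO3 (2.5 equiv), MeCN, 0 °C to rt
Reagents that add atoms: none
Why: Proposed new method: K2CO3 deprotonates the phenol of 3 and, in small stationary concentration, the benzylic position of 11 to give the ylide 12; conjugate addition of 12 to the ring-bound carbon of the nitroalkene forms C2–C3 and the nitronate betaine 13, whose phenoxide displaces the thiolane at the benzylic carbon with inversion to form O1–C2 and set sulfide 6 free. The closest known reaction types are the catalytic asymmetric (4+1) annulation of 2-(2-nitrovinyl)phenols with carbonyl-stabilised sulfonium ylides and the epoxidation of aldehydes and aziridination of imines by chiral benzylsulfonium ylides under hydroxide or carbonate; a semi-stabilised benzylic ylide has not been shown on this acceptor class. Ring B closes in the 5-exo-tet mode, the departing sulfur lying outside the new ring. C2 is controlled by the C2-symmetric thiolane, which fixes the conformation of the ylide and shields one of its faces, and the inversion in the displacement turns this into the (2S) centre. C3 is set relative to C2: the betaine diastereomer that places aryl and nitromethyl trans in the transition state of closure reacts faster, and reversal of the Michael addition should drain the other. The step needs C-attack at the nitroalkene to win over benzyl transfer to the phenoxide oxygen, and closure through the phenoxide to win over closure through the nitronate carbon or oxygen (cyclopropane, isoxazoline N-oxide); the hindered, delocalised phenoxide of 3 is a poor partner for intermolecular alkylation yet sits five atoms from the sulfonium carbon in 13, and the triflate counter-ion removes bromide as a cause of reversible dealkylation. Any minor enantiomer would be removed by crystallisation of 14 or of the acid 16.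

Step 9
Reactants: 14 4-[(2S,3R)-5-bromo-7-methoxy-3-(nitromethyl)-2,3-dihydro-1-benzofuran-2-yl]-2-methoxyphenyl 2,2-dimethylpropanoate
Product: 16 (2S,3S)-5-bromo-7-methoxy-2-[3-methoxy-4-(pivaloyloxy)phenyl]-2,3-dihydro-1-benzofuran-3-carboxylic acid, via nitrolic acid 15 (not isolated)
Conditions: NaNO2, AcOH, DMSO, 35 °C
Reagents that add atoms: water, O
Why: Nef-type oxidative conversion of a primary nitroalkane into a carboxylic acid: C-nitrosation gives the nitrolic acid 15, which loses nitrous acid and is hydrolysed to the acid. The weakly acidic medium avoids the C3 aldehyde and the basic conditions that could open ring B by β-elimination, so C3 keeps its spatial arrangement (the descriptor changes from R to S only through the priority of the carboxyl group).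

Step 10
Reactants: 16 (2S,3S)-5-bromo-7-methoxy-2-[3-methoxy-4-(pivaloyloxy)phenyl]-2,3-dihydro-1-benzofuran-3-carboxylic acid
Product: 17 4-[(2S,3R)-5-bromo-3-(hydroxymethyl)-7-methoxy-2,3-dihydro-1-benzofuran-2-yl]-2-methoxyphenyl 2,2-dimethylpropanoate
Conditions: BH3·THF, THF, 0 °C to rt; MeOH quench
Reagents that add atoms: none
Why: Borane reduces a carboxylic acid much faster than an aryl ester and leaves the aryl bromide alone; no bond to C3 is broken.

Step 11
Reactants: 17 4-[(2S,3R)-5-bromo-3-(hydroxymethyl)-7-methoxy-2,3-dihydro-1-benzofuran-2-yl]-2-methoxyphenyl 2,2-dimethylpropanoate; 18 ethynyltrimethylsilane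
Product: 19 4-[(2S,3R)-3-(hydroxymethyl)-7-methoxy-5-[(trimethylsilyl)ethynyl]-2,3-dihydro-1-benzofuran-2-yl]-2-methoxyphenyl 2,2-dimethylpropanoate
Conditions: PdCl2(PhCN)2, P(t-Bu)3, CuI, i-Pr2NH, dioxane, rt to 45 °C
Reagents that add atoms: none
Why: Sonogashira coupling; the bulky electron-rich phosphine lets zerovalent palladium insert into the electron-rich aryl bromide at low temperature, which spares the pivalate and the free alcohol.

Step 12
Reactants: 19 4-[(2S,3R)-3-(hydroxymethyl)-7-methoxy-5-[(trimethylsilyl)ethynyl]-2,3-dihydro-1-benzofuran-2-yl]-2-methoxyphenyl 2,2-dimethylpropanoate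
Product: 20 4-[(2S,3R)-5-ethynyl-3-(hydroxymethyl)-7-methoxy-2,3-dihydro-1-benzofuran-2-yl]-2-methoxyphenol
Conditions: K2CO3, MeOH, rt to 40 °C
Reagents that add atoms: none
Why: Methanolysis: methoxide cleaves the C(sp)–Si bond and the phenolic pivalate in one operation; the stereocentres are not involved.

Step 13
Reactants: 21 dihydroconiferyl alcohol (4-(3-hydroxypropyl)-2-methoxyphenol)
Product: 22 4-(3-hydroxypropyl)-2-iodo-6-methoxyphenol
Conditions: I2, NaHCO3, THF/H2O, 0 °C to rt
Reagents that add atoms: iodine, II
Why: Electrophilic iodination of the phenoxide; the para position is blocked by the side chain and one ortho position by methoxyl, so iodine enters the single free ortho carbon.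

Step 14
Reactants: 20 4-[(2S,3R)-5-ethynyl-3-(hydroxymethyl)-7-methoxy-2,3-dihydro-1-benzofuran-2-yl]-2-methoxyphenol; 22 4-(3-hydroxypropyl)-2-iodo-6-methoxyphenol
Product: 24 4-[(2S,3R)-3-(hydroxymethyl)-5-[5-(3-hydroxypropyl)-7-methoxy-1-benzofuran-2-yl]-7-methoxy-2,3-dihydro-1-benzofuran-2-yl]-2-methoxyphenol (CNP0308311.1), via 2-alkynylphenol 23 (not isolated)
Conditions: PdCl2(PPh3)2, CuI, Et3N, DMF, 60 °C, degassed
Reagents that add atoms: none
Why: Sonogashira coupling of the 2-iodophenol with the arylacetylene gives the 2-alkynylphenol 23, whose hydroxyl adds across the metal-activated triple bond (5-endo-dig) to close ring D. This tandem coupling–cycloisomerisation is the standard entry to 2-arylbenzofurans and tolerates free hydroxyl groups, so the target is reached without a deprotection step.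

## Compound list

1 | 5-bromo-2-hydroxy-3-methoxybenzaldehyde (5-bromo-o-vanillin) | COc1cc(Br)cc(C=O)c1O | starting material
2 | nitromethane | C[N+](=O)[O-] | starting material
3 | 4-bromo-2-methoxy-6-[(E)-2-nitroethenyl]phenol | COc1cc(Br)cc(/C=C/[N+](=O)[O-])c1O | intermediate
4 | (2R,5R)-hexane-2,5-diol | C[C@@H](O)CC[C@@H](C)O | starting material
5 | (2R,5R)-hexane-2,5-diyl dimethanesulfonate | C[C@@H](OS(C)(=O)=O)CC[C@@H](C)OS(C)(=O)=O | intermediate
6 | (2S,5S)-2,5-dimethylthiolane | C[C@H]1CC[C@H](C)S1 | intermediate
7 | vanillin (4-hydroxy-3-methoxybenzaldehyde) | COc1cc(C=O)ccc1O | starting material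
8 | 4-formyl-2-methoxyphenyl 2,2-dimethylpropanoate | COc1cc(C=O)ccc1OC(=O)C(C)(C)C | intermediate
9 | 4-(hydroxymethyl)-2-methoxyphenyl 2,2-dimethylpropanoate | COc1cc(CO)ccc1OC(=O)C(C)(C)C | intermediate
10 | 4-(bromomethyl)-2-methoxyphenyl 2,2-dimethylpropanoate | COc1cc(CBr)ccc1OC(=O)C(C)(C)C | intermediate
11 | (2S,5S)-1-(3-methoxy-4-pivaloyloxybenzyl)-2,5-dimethylthiolanium trifluoromethanesulfonate | C[C@H]1CC[C@H](C)[S+]1Cc1ccc(OC(=O)C(C)(C)C)c(OC)c1.[O-]S(=O)(=O)C(F)(F)F | intermediate
12 | (2S,5S)-2,5-dimethylthiolanium (3-methoxy-4-pivaloyloxyphenyl)methylide (sulfonium ylide) | C[C@H]1CC[C@H](C)[S+]1[CH-]c1ccc(OC(=O)C(C)(C)C)c(OC)c1 | intermediate (not isolated)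
13 | nitronate betaine: (2S,5S)-2,5-dimethylthiolanium bearing at sulfur the (1R,2R)-2-(5-bromo-2-hydroxy-3-methoxyphenyl)-1-(3-methoxy-4-pivaloyloxyphenyl)-3-nitronatopropyl group (zwitterion, drawn with the phenol protonated) | COc1cc(Br)cc([C@H](C=[N+]([O-])[O-])[C@H](c2ccc(OC(=O)C(C)(C)C)c(OC)c2)[S+]2[C@@H](C)CC[C@@H]2C)c1O | intermediate (not isolated)
14 | 4-[(2S,3R)-5-bromo-7-methoxy-3-(nitromethyl)-2,3-dihydro-1-benzofuran-2-yl]-2-methoxyphenyl 2,2-dimethylpropanoate | COc1cc([C@H]2Oc3c(OC)cc(Br)cc3[C@@H]2C[N+](=O)[O-])ccc1OC(=O)C(C)(C)C | intermediate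
15 | 4-[(2S,3R)-5-bromo-3-[(hydroxyimino)(nitro)methyl]-7-methoxy-2,3-dihydro-1-benzofuran-2-yl]-2-methoxyphenyl 2,2-dimethylpropanoate (nitrolic acid) | COc1cc([C@H]2Oc3c(OC)cc(Br)cc3[C@@H]2C(=NO)[N+](=O)[O-])ccc1OC(=O)C(C)(C)C | intermediate (not isolated)
16 | (2S,3S)-5-bromo-7-methoxy-2-[3-methoxy-4-(pivaloyloxy)phenyl]-2,3-dihydro-1-benzofuran-3-carboxylic acid | COc1cc([C@H]2Oc3c(OC)cc(Br)cc3[C@@H]2C(=O)O)ccc1OC(=O)C(C)(C)C | intermediate
17 | 4-[(2S,3R)-5-bromo-3-(hydroxymethyl)-7-methoxy-2,3-dihydro-1-benzofuran-2-yl]-2-methoxyphenyl 2,2-dimethylpropanoate | COc1cc([C@H]2Oc3c(OC)cc(Br)cc3[C@@H]2CO)ccc1OC(=O)C(C)(C)C | intermediate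
18 | ethynyltrimethylsilane | C#C[Si](C)(C)C | starting material
19 | 4-[(2S,3R)-3-(hydroxymethyl)-7-methoxy-5-[(trimethylsilyl)ethynyl]-2,3-dihydro-1-benzofuran-2-yl]-2-methoxyphenyl 2,2-dimethylpropanoate | COc1cc([C@H]2Oc3c(OC)cc(C#C[Si](C)(C)C)cc3[C@@H]2CO)ccc1OC(=O)C(C)(C)C | intermediate
20 | 4-[(2S,3R)-5-ethynyl-3-(hydroxymethyl)-7-methoxy-2,3-dihydro-1-benzofuran-2-yl]-2-methoxyphenol | COc1cc([C@H]2Oc3c(OC)cc(C#C)cc3[C@@H]2CO)ccc1O | intermediate
21 | dihydroconiferyl alcohol (4-(3-hydroxypropyl)-2-methoxyphenol) | COc1cc(CCCO)ccc1O | starting material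
22 | 4-(3-hydroxypropyl)-2-iodo-6-methoxyphenol | COc1cc(CCCO)cc(I)c1O | intermediate
23 | 4-[(2S,3R)-5-{[2-hydroxy-5-(3-hydroxypropyl)-3-methoxyphenyl]ethynyl}-3-(hydroxymethyl)-7-methoxy-2,3-dihydro-1-benzofuran-2-yl]-2-methoxyphenol | COc1cc([C@H]2Oc3c(OC)cc(C#Cc4cc(CCCO)cc(OC)c4O)cc3[C@@H]2CO)ccc1O | intermediate (not isolated)
24 | 4-[(2S,3R)-3-(hydroxymethyl)-5-[5-(3-hydroxypropyl)-7-methoxy-1-benzofuran-2-yl]-7-methoxy-2,3-dihydro-1-benzofuran-2-yl]-2-methoxyphenol (CNP0308311.1) | COc1cc([C@H]2Oc3c(OC)cc(-c4cc5cc(CCCO)cc(OC)c5o4)cc3[C@@H]2CO)ccc1O | target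

## Step count and least certain steps

Total: 14 steps. Longest linear sequence: 10 steps (steps 4, 5, 6, 7, 8, 9, 10, 11, 12 and 14, from vanillin 7).

**Step 8 (key step, proposed new method).**
- What may go wrong: transfer of the benzyl group from sulfur to the phenoxide oxygen of 3, since a benzylsulfonium ion is itself an alkylating agent.
- What may go wrong: closure of 13 through the nitronate instead of the phenoxide.
- What may go wrong: insufficient or reversed facial selectivity, since the sense of induction is extrapolated from carbonyl additions.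
- Fallback with known chemistry, setting out from 1 and 10 and coming back at 20:
  - Aldehyde 1 is O-alkylated with bromide 10 (K2CO3, DMF) to give the O-benzylated aldehyde F1.
  - Wittig reaction with Ph3P=CHOMe gives the enol ether F2, which pyridinium chlorochromate, (C5H5NH)[CrO3Cl], oxidises to the methyl arylacetate F3.
  - Diazo transfer (4-acetamidobenzenesulfonyl azide, DBU) gives the aryldiazoacetate F4.
  - Intramolecular insertion of the rhodium carbene into the benzylic ether C–H bond, catalysed by dirhodium tetrakis[N-phthaloyl-(R)-tert-leucinate], Rh2(R-PTTL)4, or its antipode (whichever leads to the (2S) series), gives the cis ester F5.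
  - NaOMe in MeOH epimerises C3 and removes the pivalate to give the trans phenolic ester F6.
  - LiBH4 reduces the ester to the bromo diol F7, which is the same compound as A3.
  - Sonogashira coupling with 18 as in step 11 gives the silylalkyne F8, and K2CO3 in MeOH then gives 20.

**Step 7.**
- What may go wrong: slow and reversible alkylation of the hindered secondary-alkyl sulfide, with hydrolysis of the benzylic bromide in the two-phase medium taking over.
- Fallback, setting out from 9 and 6 and coming back at 11: alcohol 9 is treated with Tf2O and pyridine in CH2Cl2 at −20 °C to form the benzylic triflate F9 in the flask, which alkylates 6 irreversibly to give 11 directly.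

**Step 9.**
- What may go wrong: stalling at the nitrolic acid stage, nitrosation of the electron-rich rings by excess nitrous acid, or loss of configuration at C3 during the long reaction at 35 °C.
- Fallback, setting out from 14 and coming back at 17: the nitronate is formed with KOt-Bu in THF/MeOH at −78 °C and ozonised at that temperature (Nef reaction by ozonolysis of the nitronate) to the aldehyde F10. NaBH4 added to the cold mixture reduces F10 before it can eliminate, giving 17 and bypassing 16.

**Step 14.**
- What may go wrong: slow oxidative addition into the electron-rich iodophenoxide, so that copper-mediated oxidative dimerisation of alkyne 20 overtakes the cross-coupling, or arrest at the open alkynylphenol 23.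
- Fallback, setting out from 22 and 20 and coming back at 24: 22 is acetylated (Ac2O, pyridine) to the diacetate F11, whose C–I bond is more electrophilic. Sonogashira coupling with 20 at rt gives the diarylalkyne diacetate F12. Cs2CO3 in MeOH/DMF at 60 °C then removes both acetates and closes ring D by base-mediated 5-endo-dig addition of the phenoxide (through 23) to give 24.

## Further compounds

F1 | step 8 | 4-[(4-bromo-2-formyl-6-methoxyphenoxy)methyl]-2-methoxyphenyl 2,2-dimethylpropanoate | COc1cc(Br)cc(C=O)c1OCc1ccc(OC(=O)C(C)(C)C)c(OC)c1
F2 | step 8 | 4-{[4-bromo-2-methoxy-6-(2-methoxyethenyl)phenoxy]methyl}-2-methoxyphenyl 2,2-dimethylpropanoate (E/Z mixture) | COC=Cc1cc(Br)cc(OC)c1OCc1ccc(OC(=O)C(C)(C)C)c(OC)c1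
F3 | step 8 | methyl 2-[5-bromo-3-methoxy-2-({3-methoxy-4-[(2,2-dimethylpropanoyl)oxy]phenyl}methoxy)phenyl]acetate | COC(=O)Cc1cc(Br)cc(OC)c1OCc1ccc(OC(=O)C(C)(C)C)c(OC)c1
F4 | step 8 | methyl 2-[5-bromo-3-methoxy-2-({3-methoxy-4-[(2,2-dimethylpropanoyl)oxy]phenyl}methoxy)phenyl]-2-diazoacetate | COC(=O)C(=[N+]=[N-])c1cc(Br)cc(OC)c1OCc1ccc(OC(=O)C(C)(C)C)c(OC)c1
F5 | step 8 | methyl (2S,3R)-5-bromo-7-methoxy-2-[3-methoxy-4-(pivaloyloxy)phenyl]-2,3-dihydro-1-benzofuran-3-carboxylate (cis) | COc1cc([C@H]2Oc3c(OC)cc(Br)cc3[C@H]2C(=O)OC)ccc1OC(=O)C(C)(C)C
F6 | step 8 | methyl (2S,3S)-5-bromo-2-(4-hydroxy-3-methoxyphenyl)-7-methoxy-2,3-dihydro-1-benzofuran-3-carboxylate (trans) | COc1cc([C@H]2Oc3c(OC)cc(Br)cc3[C@@H]2C(=O)OC)ccc1O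
F7 | step 8 | 4-[(2S,3R)-5-bromo-3-(hydroxymethyl)-7-methoxy-2,3-dihydro-1-benzofuran-2-yl]-2-methoxyphenol (same compound as A3) | COc1cc([C@H]2Oc3c(OC)cc(Br)cc3[C@@H]2CO)ccc1O
F8 | step 8 | 4-[(2S,3R)-3-(hydroxymethyl)-7-methoxy-5-[(trimethylsilyl)ethynyl]-2,3-dihydro-1-benzofuran-2-yl]-2-methoxyphenol | COc1cc([C@H]2Oc3c(OC)cc(C#C[Si](C)(C)C)cc3[C@@H]2CO)ccc1O
F9 | step 7 | 2-methoxy-4-{[(trifluoromethanesulfonyl)oxy]methyl}phenyl 2,2-dimethylpropanoate | COc1cc(COS(=O)(=O)C(F)(F)F)ccc1OC(=O)C(C)(C)C
F10 | step 9 | 4-[(2S,3S)-5-bromo-3-formyl-7-methoxy-2,3-dihydro-1-benzofuran-2-yl]-2-methoxyphenyl 2,2-dimethylpropanoate | COc1cc([C@H]2Oc3c(OC)cc(Br)cc3[C@@H]2C=O)ccc1OC(=O)C(C)(C)C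
F11 | step 14 | 3-(4-acetoxy-3-iodo-5-methoxyphenyl)propyl acetate | COc1cc(CCCOC(C)=O)cc(I)c1OC(C)=O
F12 | step 14 | 3-[4-acetoxy-3-({(2S,3R)-2-(4-hydroxy-3-methoxyphenyl)-3-(hydroxymethyl)-7-methoxy-2,3-dihydro-1-benzofuran-5-yl}ethynyl)-5-methoxyphenyl]propyl acetate | COc1cc([C@H]2Oc3c(OC)cc(C#Cc4cc(CCCOC(C)=O)cc(OC)c4OC(C)=O)cc3[C@@H]2CO)ccc1O
A1 | alternative 1 | (2S,3R)-2-[4-(tert-butyldimethylsilyloxy)-3-methoxyphenyl]-3-[(tert-butyldimethylsilyloxy)methyl]-5-{5-[3-(tert-butyldimethylsilyloxy)propyl]-7-methoxy-1-benzofuran-2-yl}-2,3-dihydro-1-benzofuran-7-ol | COc1cc([C@H]2Oc3c(O)cc(-c4cc5cc(CCCO[Si](C)(C)C(C)(C)C)cc(OC)c5o4)cc3[C@@H]2CO[Si](C)(C)C(C)(C)C)ccc1O[Si](C)(C)C(C)(C)C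
A2 | alternative 1 | ethynyl ether of (1S,2R)-3-(tert-butyldimethylsilyloxy)-1-[4-(tert-butyldimethylsilyloxy)-3-methoxyphenyl]-2-(4-{5-[3-(tert-butyldimethylsilyloxy)propyl]-7-methoxy-1-benzofuran-2-yl}furan-2-yl)propan-1-ol | COc1cc([C@H]([C@@H](CO[Si](C)(C)C(C)(C)C)c2cc(-c3cc4cc(CCCO[Si](C)(C)C(C)(C)C)cc(OC)c4o3)co2)OC#C)ccc1O[Si](C)(C)C(C)(C)C
A3 | alternative 2 | (2S,3R)-5-bromo-2-(4-hydroxy-3-methoxyphenyl)-3-(hydroxymethyl)-7-methoxy-2,3-dihydro-1-benzofuran | COc1cc([C@H]2Oc3c(OC)cc(Br)cc3[C@@H]2CO)ccc1O
A4 | alternative 2 | (3R)-3-(5-bromo-2-hydroxy-3-methoxyphenyl)-4-hydroxy-2-(4-hydroxy-3-methoxyphenyl)butanoic acid (either C2 epimer) | COc1cc(C(C(=O)O)[C@@H](CO)c2cc(Br)cc(OC)c2O)ccc1O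
A5 | alternative 3 | tris-pivalate of the target: 4-[(2S,3R)-7-methoxy-5-{7-methoxy-5-[3-(pivaloyloxy)propyl]-1-benzofuran-2-yl}-3-[(pivaloyloxy)methyl]-2,3-dihydro-1-benzofuran-2-yl]-2-methoxyphenyl 2,2-dimethylpropanoate | COc1cc([C@H]2Oc3c(OC)cc(-c4cc5cc(CCCOC(=O)C(C)(C)C)cc(OC)c5o4)cc3[C@@H]2COC(=O)C(C)(C)C)ccc1OC(=O)C(C)(C)C
A6 | alternative 3 | 4-[(2S,3R)-5-(2,2-dimethoxy-1-{2-methoxy-4-[3-(pivaloyloxy)propyl]phenoxy}ethyl)-7-methoxy-3-[(pivaloyloxy)methyl]-2,3-dihydro-1-benzofuran-2-yl]-2-methoxyphenyl 2,2-dimethylpropanoate (either epimer at the aryloxy carbon) | COc1cc([C@H]2Oc3c(OC)cc(C(Oc4ccc(CCCOC(=O)C(C)(C)C)cc4OC)C(OC)OC)cc3[C@@H]2COC(=O)C(C)(C)C)ccc1OC(=O)C(C)(C)C
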